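**Plan**

- Locants: ring C1 (oxirane carbon carrying C1'H2OAc), C2, C3, C4=C5(CH3), C6(=O), C7, C8 (spiro oxirane carbon), C9, C10 (oxirane CH); exocyclic C11 on C8 carries CH3 and C12H2OAc.
- Retrosynthesis: C6=O comes from the carbinol and both oxiranes from the allylic alcohols C1=C10/C1'–OH and C8=C11/C12–OH. The ring is opened at C5–C6, because C5 bears CH3 and the carbonyl carbon while H on C4 is cis to C6, the pattern left by syn addition of H and an aldehyde carbon across a methyl-capped alkyne C4≡C5. The open ynal is cut at C7–C8, C8–C9 and C1–C2.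
- Forward: 2-butyne-1,4-diol supplies C9–C10=C1–C1' (hydroalumination–iodination), a Negishi coupling adds C2–C5, propargyl alcohol adds C8/C11/C12 (copper coupling, anti-carbomagnesiation–iodination) and a Reformatsky reagent adds C7–C6. The only ring, the ten-membered one, then closes by nickel-catalysed reductive ynal cyclisation.
- Stereochemistry: the three alkene geometries come from anti-hydroalumination, anti-carbomagnesiation and syn Ni–H delivery. All four stereocentres come from one double Sharpless epoxidation with D-(−)-diethyl tartrate. The uncontrolled C6 carbinol is oxidised last, after acetylation, so that no free hydroxymethyl group ever faces the ketone.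

Key step: step 11

Remark on the chemistry: TBS = tert-butyldimethylsilyl, TIPS = triisopropylsilyl; C6 formed in step 11 is not controlled, so 20 and 21 are racemic and 22–24 are C6-epimer pairs that merge in step 16.

**Step 1**
Reactants: 1 2-butyne-1,4-diol
Product: 2 4-(TBS-oxy)but-2-yn-1-ol
Conditions: NaH (1.0 equiv), THF, 0 °C to rt; then TBSCl (1.0 equiv)
Reagents that add atoms: tert-butyldimethylsilyl chloride, CC(C)(C)[Si](C)(C)Cl
Why: O-silylation of the sparingly soluble monosodium alkoxide of a symmetrical diol should stop at the mono-ether, which distinguishes the future C1' oxygen from the C9 oxygen.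

**Step 2**
Reactants: 2 4-(TBS-oxy)but-2-yn-1-ol
Product: 4 (2Z)-4-(TBS-oxy)-3-iodobut-2-en-1-ol, via cyclic sodium alkenylalanate 3 (not isolated)
Conditions: NaAlH2(OCH2CH2OMe)2 (1.5 equiv), THF, 0 °C; then I2, THF, −78 to 0 °C
Reagents that add atoms: iodine, I-I
Why: Hydroxyl-directed trans-hydroalumination of the propargylic alcohol puts aluminium on the alkyne carbon remote from the free hydroxyl, and iodinolysis with retention should give the Z iodide in which C9 is cis to the position that will carry C2.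

**Step 3**
Reactants: 4 (2Z)-4-(TBS-oxy)-3-iodobut-2-en-1-ol; 5 5-bromopent-2-yne
Product: 7 (2E)-3-[(TBS-oxy)methyl]oct-2-en-6-yn-1-ol, via pent-3-yn-1-ylzinc bromide 6 (not isolated)
Conditions: 5, Zn dust, LiCl, THF, 40 °C; then 4, 6 (2.5 equiv), Pd(OAc)2 (2 mol %), SPhos (4 mol %), THF, rt
Reagents that add atoms: none
Why: Negishi coupling of an alkenyl iodide with a primary alkylzinc halide proceeds with retention of geometry and tolerates a free hydroxyl under Pd/SPhos catalysis, joining C1 to C2.

**Step 4**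
Reactants: 7 (2E)-3-[(TBS-oxy)methyl]oct-2-en-6-yn-1-ol
Product: 8 (2E)-1-bromo-3-[(TBS-oxy)methyl]oct-2-en-6-yne
Conditions: CBr4, PPh3, CH2Cl2, 0 °C
Reagents that add atoms: tetrabromomethane, BrC(Br)(Br)Br
Why: Appel bromination converts the primary allylic alcohol to the bromide under neutral conditions without allylic transposition or loss of the silyl ether.

**Step 5**
Reactants: 8 (2E)-1-bromo-3-[(TBS-oxy)methyl]oct-2-en-6-yne; 9 propargyl alcohol
Product: 10 (5E)-6-[(TBS-oxy)methyl]undec-5-ene-2,9-diyn-1-ol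
Conditions: CuI, NaI, K2CO3, DMF, rt
Reagents that add atoms: none
Why: Copper-mediated alkynylation of a primary allylic halide by the terminal alkyne should give the skipped enyne by direct substitution at C9, because the SN2' terminus C1 is fully substituted.

**Step 6**
Reactants: 10 (5E)-6-[(TBS-oxy)methyl]undec-5-ene-2,9-diyn-1-ol
Product: 12 (2Z,5E)-3-iodo-2-methyl-6-[(TBS-oxy)methyl]undeca-2,5-dien-9-yn-1-ol, via five-membered oxamagnesacycle 11 (not isolated)
Conditions: MeMgCl (4 equiv), CuI (20 mol %), THF, −20 °C to rt; then I2, THF, −78 to 0 °C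
Reagents that add atoms: methylmagnesium chloride, C[Mg]Cl; iodine, I-I
Why: Copper-catalysed anti-carbomagnesiation of the propargylic alkoxide delivers methyl to C11 and magnesium to C8 within a chelate, and iodinolysis with retention fixes the tetrasubstituted geometry (iodine cis to C12, C9 cis to CH3) while the undirected C4≡C5 alkyne is left alone.

**Step 7**
Reactants: 12 (2Z,5E)-3-iodo-2-methyl-6-[(TBS-oxy)methyl]undeca-2,5-dien-9-yn-1-ol
Product: 13 (2Z,5E)-1-(TBS-oxy)-3-iodo-2-methyl-6-[(TBS-oxy)methyl]undeca-2,5-dien-9-yne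
Conditions: TBSCl, imidazole, DMF, rt
Reagents that add atoms: tert-butyldimethylsilyl chloride, CC(C)(C)[Si](C)(C)Cl
Why: Imidazole-mediated silylation masks the C12 hydroxyl, which would otherwise quench the organometallic steps and form a six-membered lactol with the C6 aldehyde.

**Step 8**
Reactants: 13 (2Z,5E)-1-(TBS-oxy)-3-iodo-2-methyl-6-[(TBS-oxy)methyl]undeca-2,5-dien-9-yne; 14 tert-butyl bromoacetate
Product: 16 tert-butyl (3Z,5E)-3-[1-(TBS-oxy)propan-2-ylidene]-6-[(TBS-oxy)methyl]undec-5-en-9-ynoate, via (2-tert-butoxy-2-oxoethyl)zinc bromide 15 (not isolated)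
Conditions: 14, Zn dust, Me3SiCl (cat.), THF, 40 °C; then 13, Pd2(dba)3 (2.5 mol %), XPhos (6 mol %), THF, 50 °C
Reagents that add atoms: none
Why: Palladium-catalysed coupling of a Reformatsky reagent with an alkenyl iodide (Negishi-type alkenylation of a zinc ester enolate) attaches C7–C6 to C8 with retention under non-basic conditions, so the double bond should not move into conjugation.

**Step 9**
Reactants: 16 tert-butyl (3Z,5E)-3-[1-(TBS-oxy)propan-2-ylidene]-6-[(TBS-oxy)methyl]undec-5-en-9-ynoate
Product: 17 (3Z,5E)-3-[1-(TBS-oxy)propan-2-ylidene]-6-[(TBS-oxy)methyl]undec-5-en-9-yn-1-ol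
Conditions: iBu2AlH (2.5 equiv), CH2Cl2, −78 to 0 °C; aqueous KNaC4H4O6
Reagents that add atoms: none
Why: Full hydride reduction of the ester gives the homoallylic alcohol without touching alkyne, alkenes or silyl ethers, so that the sensitive β,γ-unsaturated aldehyde is released only just before use.

**Step 10**
Reactants: 17 (3Z,5E)-3-[1-(TBS-oxy)propan-2-ylidene]-6-[(TBS-oxy)methyl]undec-5-en-9-yn-1-ol
Product: 18 (3Z,5E)-3-[1-(TBS-oxy)propan-2-ylidene]-6-[(TBS-oxy)methyl]undec-5-en-9-ynal
Conditions: Dess–Martin periodinane, NaHCO3, CH2Cl2, 0 °C to rt; used at once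
Reagents that add atoms: none
Why: Buffered Dess–Martin oxidation is the standard way to a β,γ-unsaturated aldehyde from a homoallylic alcohol without shifting the double bond.

**Step 11**
Reactants: 18 (3Z,5E)-3-[1-(TBS-oxy)propan-2-ylidene]-6-[(TBS-oxy)methyl]undec-5-en-9-ynal
Product: 20 rac-(4E)-1-[(TBS-oxy)methyl]-8-[1-(TBS-oxy)propan-2-ylidene]-5-methyl-6-(TIPS-oxy)cyclodeca-1(10),4-diene (plan locants; C2 and C9 cis on C1=C10; C12 cis to C7), via oxanickelacyclopentene 19 (not isolated)
Conditions: Ni(cod)2 (30 mol %), IMes (1,3-dimesitylimidazol-2-ylidene, 30 mol %), iPr3SiH (5 equiv), THF, rt; slow addition of 18 to a final 0.002 M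
Reagents that add atoms: triisopropylsilane, CC(C)[SiH](C(C)C)C(C)C
Why: Zerovalent nickel carrying the small carbene binds the C4≡C5 alkyne and the C6 aldehyde and undergoes oxidative cyclisation to nickelacycle 19, which already holds the C5–C6 bond; σ-bond metathesis of its Ni–O bond with the silane and C–H reductive elimination then place hydrogen on C4 on the same side as C6, so the ring-trans trisubstituted alkene and the silyl ether arise together. The closest known reaction type is the carbene–nickel/silane reductive coupling of aldehydes with alkynes run intramolecularly as an ynal macrocyclisation; a ten-membered ring is smaller than the rings usually closed this way. The ten-membered carbocycle closes in the endo mode, both alkyne carbons becoming ring members. The new carbinol centre C6 is not controlled, since nothing in substrate or catalyst distinguishes the aldehyde faces, and this is harmless because C6 becomes the ketone in step 16; the E geometry is fixed by the syn addition. The step needs C5 rather than C4 to bond (endo ten-membered versus exo nine-membered ring), which the small carbene should secure by coupling at the alkyne carbon with the smaller substituent (CH3 against the CH2 tether). It also needs ring closure to outrun oligomerisation, which slow addition at high dilution and the chain fold imposed by the ring-cis C1=C10 and the Z C8=C11 alkenes should secure.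

**Step 12**
Reactants: 20 (macrocyclic tris-silyl ether)
Product: 21 rac-(4E)-1-(hydroxymethyl)-8-(1-hydroxypropan-2-ylidene)-5-methyl-6-(TIPS-oxy)cyclodeca-1(10),4-diene (geometries as in 20)
Conditions: HF·pyridine, pyridine, THF, 0 °C to rt
Reagents that add atoms: none
Why: Buffered HF·pyridine cleaves primary TBS ethers much faster than a hindered secondary TIPS ether, freeing both allylic hydroxymethyl groups while C6 stays protected.

**Step 13**
Reactants: 21 (macrocyclic diol)
Product: 22 1,10:8,11-bis-epoxide of 21 with C1 R, C10 R, C11 R and the C8 spiro centre carrying C9 on the oxirane face of the C11 methyl (both C6 epimers)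
Conditions: Ti(OiPr)4 (0.5 equiv), D-(−)-diethyl tartrate (0.6 equiv), tBuOOH (4 equiv, decane), 4 Å molecular sieves, CH2Cl2, −20 °C
Reagents that add atoms: tert-butyl hydroperoxide, CC(C)(C)OO
Why: Sharpless asymmetric epoxidation acts only on the two allylic alcohols (the C4=C5 allylic silyl ether has no directing hydroxyl), and D-(−)-tartrate delivers oxygen to the face that makes each hydroxymethyl-bearing oxirane carbon R (C1 and C11, opposite to the 2S sense given by L-(+)-tartrate), the fixed alkene geometries then setting C10 and C8.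

**Step 14**
Reactants: 22 (bis-epoxy diol)
Product: 23 C1',C12-diacetate of 22
Conditions: Ac2O, pyridine, DMAP (cat.), CH2Cl2, 0 °C
Reagents that add atoms: acetic anhydride, CC(=O)OC(C)=O
Why: Acetylation of two primary alcohols with Ac2O/pyridine is routine and leaves the oxiranes and the TIPS ether intact.

**Step 15**
Reactants: 23 (bis-epoxy diacetate TIPS ether)
Product: 24 C6 carbinol of 23 (both C6 epimers)
Conditions: Bu4NF, AcOH (1:1), THF, 0 °C to rt
Reagents that add atoms: none
Why: Acetic acid-buffered fluoride removes the TIPS ether without the basicity that would cleave the acetates and without the acidity that would open the tetrasubstituted oxirane.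

**Step 16**
Reactants: 24 (C6 carbinol)
Product: 25 CNP0185847.3, (4E)-1',12-diacetoxy-1,10:8,11-diepoxy-5-methylcyclodec-4-en-6-one skeleton with 1R,8S,10R,11R (plan locants)
Conditions: Dess–Martin periodinane, NaHCO3, CH2Cl2, 0 °C
Reagents that add atoms: none
Why: Neutral Dess–Martin oxidation of the secondary allylic alcohol gives the E-enone and merges both C6 epimers into the single target, so the base-sensitive β,γ-epoxy ketone appears only in the last, buffered step.

**Compound list**

1 | 2-butyne-1,4-diol | OCC#CCO | starting material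
2 | 4-(TBS-oxy)but-2-yn-1-ol | CC(C)(C)[Si](C)(C)OCC#CCO | intermediate
3 | cyclic sodium alkenylalanate (Al on O1 and C3 of the Z-butene unit, two 2-methoxyethoxy groups; not isolated) | [Na+].COCCO[Al-]1(OCCOC)OCC=C1CO[Si](C)(C)C(C)(C)C | intermediate
4 | (2Z)-4-(TBS-oxy)-3-iodobut-2-en-1-ol | OC/C=C(\I)CO[Si](C)(C)C(C)(C)C | intermediate
5 | 5-bromopent-2-yne | CC#CCCBr | starting material
6 | pent-3-yn-1-ylzinc bromide (not isolated) | CC#CCC[Zn]Br | intermediate
7 | (2E)-3-[(TBS-oxy)methyl]oct-2-en-6-yn-1-ol | OC/C=C(/CO[Si](C)(C)C(C)(C)C)CCC#CC | intermediate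
8 | (2E)-1-bromo-3-[(TBS-oxy)methyl]oct-2-en-6-yne | BrC/C=C(/CO[Si](C)(C)C(C)(C)C)CCC#CC | intermediate
9 | propargyl alcohol | C#CCO | starting material
10 | (5E)-6-[(TBS-oxy)methyl]undec-5-ene-2,9-diyn-1-ol | OCC#CC/C=C(/CO[Si](C)(C)C(C)(C)C)CCC#CC | intermediate
11 | five-membered oxamagnesacycle (Mg on O1 and C3 of the 2-methyl-2-en-1-olate; not isolated) | CC1=C(C/C=C(/CO[Si](C)(C)C(C)(C)C)CCC#CC)[Mg]OC1 | intermediate
12 | (2Z,5E)-3-iodo-2-methyl-6-[(TBS-oxy)methyl]undeca-2,5-dien-9-yn-1-ol | OC/C(C)=C(\I)C/C=C(/CO[Si](C)(C)C(C)(C)C)CCC#CC | intermediate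
13 | (2Z,5E)-1-(TBS-oxy)-3-iodo-2-methyl-6-[(TBS-oxy)methyl]undeca-2,5-dien-9-yne | CC(C)(C)[Si](C)(C)OC/C(C)=C(\I)C/C=C(/CO[Si](C)(C)C(C)(C)C)CCC#CC | intermediate
14 | tert-butyl bromoacetate | CC(C)(C)OC(=O)CBr | starting material
15 | (2-tert-butoxy-2-oxoethyl)zinc bromide (not isolated) | CC(C)(C)OC(=O)C[Zn]Br | intermediate
16 | tert-butyl (3Z,5E)-3-[1-(TBS-oxy)propan-2-ylidene]-6-[(TBS-oxy)methyl]undec-5-en-9-ynoate | CC(C)(C)OC(=O)C/C(=C(/C)CO[Si](C)(C)C(C)(C)C)C/C=C(/CO[Si](C)(C)C(C)(C)C)CCC#CC | intermediate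
17 | (3Z,5E)-3-[1-(TBS-oxy)propan-2-ylidene]-6-[(TBS-oxy)methyl]undec-5-en-9-yn-1-ol | OCC/C(=C(/C)CO[Si](C)(C)C(C)(C)C)C/C=C(/CO[Si](C)(C)C(C)(C)C)CCC#CC | intermediate
18 | (3Z,5E)-3-[1-(TBS-oxy)propan-2-ylidene]-6-[(TBS-oxy)methyl]undec-5-en-9-ynal | O=CC/C(=C(/C)CO[Si](C)(C)C(C)(C)C)C/C=C(/CO[Si](C)(C)C(C)(C)C)CCC#CC | intermediate
19 | oxanickelacyclopentene (IMes–Ni bound to the C6 oxygen and to C4, ten-membered ring closed; not isolated) | CC(C)(C)[Si](C)(C)OC/C1=C/C/C(=C(\C)CO[Si](C)(C)C(C)(C)C)CC2O[Ni](=C3N(C=CN3c3c(C)cc(C)cc3C)c3c(C)cc(C)cc3C)C(=C2C)CC1 | intermediate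
20 | rac-(4E)-1-[(TBS-oxy)methyl]-8-[1-(TBS-oxy)propan-2-ylidene]-5-methyl-6-(TIPS-oxy)cyclodeca-1(10),4-diene | CC(C)(C)[Si](C)(C)OC/C1=C/C/C(=C(\C)CO[Si](C)(C)C(C)(C)C)CC(O[Si](C(C)C)(C(C)C)C(C)C)/C(C)=C/CC1 | intermediate
21 | rac-(4E)-1-(hydroxymethyl)-8-(1-hydroxypropan-2-ylidene)-5-methyl-6-(TIPS-oxy)cyclodeca-1(10),4-diene | OC/C1=C/C/C(=C(\C)CO)CC(O[Si](C(C)C)(C(C)C)C(C)C)/C(C)=C/CC1 | intermediate
22 | bis-epoxy diol, oxirane centres as in 25, C6 epimers | OC[C@]12CC/C=C(\C)C(O[Si](C(C)C)(C(C)C)C(C)C)C[C@]3(C[C@H]1O2)O[C@]3(C)CO | intermediate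
23 | bis-epoxy diacetate TIPS ether, C6 epimers | CC(=O)OC[C@]12CC/C=C(\C)C(O[Si](C(C)C)(C(C)C)C(C)C)C[C@]3(C[C@H]1O2)O[C@]3(C)COC(C)=O | intermediate
24 | bis-epoxy diacetate C6 carbinol, C6 epimers | CC(=O)OC[C@]12CC/C=C(\C)C(O)C[C@]3(C[C@H]1O2)O[C@]3(C)COC(C)=O | intermediate
25 | CNP0185847.3 (4E; 1R,8S,10R,11R in plan locants) | CC(=O)OC[C@]12CC/C=C(\C)C(=O)C[C@]3(C[C@H]1O2)O[C@]3(C)COC(C)=O | target

**Totals and risks**

Total step count: 16. Longest linear sequence: 16 steps (1 to 25); 5, 9 and 14 enter as bought reagents.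

Step 11. Medium-ring closure may lose to intermolecular coupling (oligomers), to exo closure at C4, or to plain hydrosilylation of the aldehyde. The fallback forms the same C5–C6 bond by Nozaki–Hiyama–Kishi cyclisation and sets out from 17. Hydrozirconation with excess Cp2Zr(H)Cl (THF, 40 °C, equilibration to zirconium on the methyl-bearing alkyne carbon) should give the bis-zirconated alkenylzirconocene F1. Iodinolysis gives the E-iodoalkenol F2, and Dess–Martin oxidation the iodo aldehyde F3. CrCl2 with catalytic NiCl2 in DMSO/THF at high dilution should close the macrocyclic allylic alcohol F4. Silylation with iPr3SiOTf and 2,6-lutidine returns to the route at 20.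

Step 13. Oxygen transfer to the tetrasubstituted exocyclic alkene may be slow or face-unselective in the C6 epimer whose silyloxy group shields the tartrate-preferred face, leaving mono-epoxide or wrong-face oxirane. The fallback removes the C6 stereocentre before epoxidation and sets out from 18. Cyclisation as in step 11 but with Et3SiH (again through 19) gives the triethylsilyl ether F5. Pyridinium p-toluenesulfonate in MeOH cleaves only that ether to the macrocyclic allylic alcohol F4, and Dess–Martin oxidation gives the bis-TBS dienone F6. HF·pyridine frees the dienone diol F7, and the epoxidation of step 13 on this achiral substrate gives the bis-epoxy diol ketone F8. Ac2O/pyridine returns to the route at 25. This order exposes a free C12 hydroxyl to the C6 ketone (hemiketal equilibrium), which is why it is held in reserve.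

Step 8. Coupling at the crowded alkenyl iodide may stall with proto-deiodination, or the new double bond may drift into conjugation with the ester. The fallback builds C7–C6 by vinylation and hydroboration and sets out from 13. Suzuki–Miyaura coupling with CH2=CHBF3K (PdCl2(dppf), Cs2CO3, THF/H2O) gives the triene F9. 9-BBN adds selectively to the monosubstituted alkene to give the B-alkyl borane F10, and oxidation with NaBO3·4H2O returns to the route at 17.

**Further compounds**

F1 | step 11 | bis-zirconated alkenylzirconocene from 17 (Cp2ZrCl on the C6 oxygen and on C5) | Cl[Zr](OCC/C(=C(/C)CO[Si](C)(C)C(C)(C)C)C/C=C(/CO[Si](C)(C)C(C)(C)C)CC/C=C(\C)[Zr](Cl)(C1C=CC=C1)C1C=CC=C1)(C1C=CC=C1)C1C=CC=C1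
F2 | step 11 | (3Z,5E,9E)-10-iodo-3-[1-(TBS-oxy)propan-2-ylidene]-6-[(TBS-oxy)methyl]undeca-5,9-dien-1-ol | OCC/C(=C(/C)CO[Si](C)(C)C(C)(C)C)C/C=C(/CO[Si](C)(C)C(C)(C)C)CC/C=C(\C)I
F3 | step 11 | (3Z,5E,9E)-10-iodo-3-[1-(TBS-oxy)propan-2-ylidene]-6-[(TBS-oxy)methyl]undeca-5,9-dienal | O=CC/C(=C(/C)CO[Si](C)(C)C(C)(C)C)C/C=C(/CO[Si](C)(C)C(C)(C)C)CC/C=C(\C)I
F4 | step 11 | rac-(4E)-macrocyclic C6 carbinol with both TBS ethers | CC(C)(C)[Si](C)(C)OC/C1=C/C/C(=C(\C)CO[Si](C)(C)C(C)(C)C)CC(O)/C(C)=C/CC1
F5 | step 13 | rac-(4E)-macrocyclic C6 triethylsilyl ether with both TBS ethers | CC(C)(C)[Si](C)(C)OC/C1=C/C/C(=C(\C)CO[Si](C)(C)C(C)(C)C)CC(O[Si](CC)(CC)CC)/C(C)=C/CC1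
F6 | step 13 | (4E)-macrocyclic dienone with both TBS ethers | CC(C)(C)[Si](C)(C)OC/C1=C/C/C(=C(\C)CO[Si](C)(C)C(C)(C)C)CC(=O)/C(C)=C/CC1
F7 | step 13 | (4E)-macrocyclic dienone diol | OC/C1=C/C/C(=C(\C)CO)CC(=O)/C(C)=C/CC1
F8 | step 13 | bis-epoxy diol ketone (oxirane centres as in 25) | OC[C@]12CC/C=C(\C)C(=O)C[C@]3(C[C@H]1O2)O[C@]3(C)CO
F9 | step 8 | (3Z,5E)-3-[1-(TBS-oxy)propan-2-ylidene]-6-[(TBS-oxy)methyl]undeca-1,5-dien-9-yne | C=C/C(=C(/C)CO[Si](C)(C)C(C)(C)C)C/C=C(/CO[Si](C)(C)C(C)(C)C)CCC#CC
F10 | step 8 | B-alkyl-9-borabicyclo[3.3.1]nonane (boron on C6) | C1CCC2CCCC1B2CC/C(=C(/C)CO[Si](C)(C)C(C)(C)C)C/C=C(/CO[Si](C)(C)C(C)(C)C)CCC#CC
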